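**Retrosynthetic overview**

1. Target 22 comes from global hydrogenolysis of the benzyl-type protected trimer 21. Trimer 21 comes from two Lewis-acid couplings of flavan-4-yl cations with C8 of a phloroglucinol ring: 19 + 14 → 20, then 17 + 20 → 21.
2. The upper and middle units come from (−)-epigallocatechin through one common C4-oxidized electrophile 17; 19 is its 3-O-galloyl ester.
3. The terminal unit 14 has its pyran ring (O1–C2–C3–C4–C4a–C8a) grown from the furan ring of 2,3-dihydrobenzofuran 12 by a one-carbon ring expansion: a semipinacol 1,2-shift of the ring A carbon from C3 to the exocyclic CH2OTs carbon, then cis-selective ketone reduction in the same flask.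
4. Enabling feature: the migrating atom is C3a of a phloroglucinol ring (flanked by O1 and the 4-ether oxygen, para to the 6-ether oxygen), bound to a tertiary carbinol C3 that carries the CH2 leaving group. The carbinol oxygen makes the shift irreversible, and the C3 symmetry of tri-ether 3 makes the acylation site and the C–H insertion site degenerate.
5. Ring order for 14: ring A (phloroglucinol) → furan ring by enantioselective rhodium carbenoid C–H insertion (sets C2) → pyran ring by expansion (C3 set by hydride); the rings of the other two units come from the chiral pool.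

Key step: step 8

Assumption: the enantiomer of Rh2(PTTL)4 used is taken to be the one that gives the (2S) configuration in step 4.

**Route**

Step 1
Reactants: 1 phloroglucinol; 2 [3,4,5-tris(benzyloxy)phenyl]methanol (3.3 equiv in all)
Product: 3 1,3,5-tris{[3,4,5-tris(benzyloxy)benzyl]oxy}benzene
Conditions: PPh3 (3.6 equiv), DIAD (3.6 equiv), THF, 0 °C to rt
Reagents that add atoms: 3,4,5-tris(benzyloxy)benzyl alcohol as second equivalent of 2, OCc1cc(OCc2ccccc2)c(OCc2ccccc2)c(OCc2ccccc2)c1; 3,4,5-tris(benzyloxy)benzyl alcohol as third equivalent of 2, OCc1cc(OCc2ccccc2)c(OCc2ccccc2)c(OCc2ccccc2)c1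
Why: Mitsunobu etherification of each of the three phenolic OH groups by one equivalent of the primary benzylic alcohol 2 (three successive etherifications in one flask, three equivalents of 2 consumed) under neutral conditions should avoid the C-alkylation that phloroglucinol shows under basic alkylation, and the C3-symmetric product makes all later ring positions equivalent.

Step 2
Reactants: 3 1,3,5-tris{[3,4,5-tris(benzyloxy)benzyl]oxy}benzene
Product: 5 methyl 2-oxo-2-(2,4,6-tris{[3,4,5-tris(benzyloxy)benzyl]oxy}phenyl)acetate, via arylglyoxylyl chloride 4 (not isolated)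
Conditions: (COCl)2, 2,6-di-tert-butyl-4-methylpyridine, CH2Cl2, 0 °C; then MeOH, pyridine, 0 °C
Reagents that add atoms: oxalyl chloride, O=C(Cl)C(Cl)=O; methanol, CO
Why: Uncatalysed Friedel–Crafts acylation of the 1,3,5-trialkoxybenzene ring should be clean because its three CH positions are equivalent and far more nucleophilic than those of the benzyl-type rings, the first acyl group deactivates the ring against a second one, and the hindered base keeps HCl away from the electron-rich benzyl ethers.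

Step 3
Reactants: 5 methyl 2-oxo-2-(2,4,6-tris{[3,4,5-tris(benzyloxy)benzyl]oxy}phenyl)acetate
Product: 7 methyl 2-diazo-2-(2,4,6-tris{[3,4,5-tris(benzyloxy)benzyl]oxy}phenyl)acetate, via tosylhydrazone 6 (not isolated)
Conditions: TsNHNH2, THF/MeOH, 60 °C; then DBU, CH2Cl2, rt
Reagents that add atoms: 4-methylbenzenesulfonohydrazide, Cc1ccc(cc1)S(=O)(=O)NN
Why: Condensation of the activated keto group to the tosylhydrazone and base-induced loss of sulfinate (Bamford–Stevens reaction under mild conditions) is the standard access to aryldiazoacetates from arylglyoxylates.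

Step 4
Reactants: 7 methyl 2-diazo-2-(2,4,6-tris{[3,4,5-tris(benzyloxy)benzyl]oxy}phenyl)acetate
Product: 8 methyl (2S,3R)-4,6-bis{[3,4,5-tris(benzyloxy)benzyl]oxy}-2-[3,4,5-tris(benzyloxy)phenyl]-2,3-dihydro-1-benzofuran-3-carboxylate
Conditions: Rh2(PTTL)4 (dirhodium tetrakis[N-phthaloyl-tert-leucinate], 1 mol %; ligand enantiomer chosen for the 2S product), toluene, −60 °C
Reagents that add atoms: none
Why: Intramolecular 1,5 C–H insertion of the donor/acceptor rhodium carbenoid into the benzylic ether C–H bond of an ortho ArCH2O group is established for 2-(benzyloxy)aryl diazoacetates with this catalyst class; the two ortho ethers are homotopic so one constitution results, and the chiral carboxylate ligands set C2 (S) and the cis C3, of which only C2 is carried on.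

Step 5
Reactants: 8 methyl (2S,3R)-4,6-bis{[3,4,5-tris(benzyloxy)benzyl]oxy}-2-[3,4,5-tris(benzyloxy)phenyl]-2,3-dihydro-1-benzofuran-3-carboxylate
Product: 10 methyl (2R,3S)-3-hydroxy-4,6-bis{[3,4,5-tris(benzyloxy)benzyl]oxy}-2-[3,4,5-tris(benzyloxy)phenyl]-2,3-dihydro-1-benzofuran-3-carboxylate, via potassium enolate 9 (not isolated)
Conditions: KN(SiMe3)2, THF, −78 °C; then 2-(phenylsulfonyl)-3-phenyloxaziridine, −78 °C; AcOH
Reagents that add atoms: 2-(phenylsulfonyl)-3-phenyloxaziridine, O=S(=O)(c1ccccc1)N1OC1c1ccccc1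
Why: Davis oxidation of the ester enolate installs the tertiary hydroxyl at C3 (oxidant expected anti to the C2 aryl group; this center is erased in step 8), while opening of the enolate by loss of the C2 aryloxide is the reverse of a 5-endo-trig closure and should not compete at −78 °C, so C2 is kept.

Step 6
Reactants: 10 methyl (2R,3S)-3-hydroxy-4,6-bis{[3,4,5-tris(benzyloxy)benzyl]oxy}-2-[3,4,5-tris(benzyloxy)phenyl]-2,3-dihydro-1-benzofuran-3-carboxylate
Product: 11 (2R,3R)-3-(hydroxymethyl)-4,6-bis{[3,4,5-tris(benzyloxy)benzyl]oxy}-2-[3,4,5-tris(benzyloxy)phenyl]-2,3-dihydro-1-benzofuran-3-ol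
Conditions: LiAlH4, THF, 0 °C
Reagents that add atoms: none
Why: Hydride reduction of the α-hydroxy ester to the 1,2-diol leaves the benzyl-type ethers and both stereocenters untouched.

Step 7
Reactants: 11 (2R,3R)-3-(hydroxymethyl)-4,6-bis{[3,4,5-tris(benzyloxy)benzyl]oxy}-2-[3,4,5-tris(benzyloxy)phenyl]-2,3-dihydro-1-benzofuran-3-ol
Product: 12 [(2R,3R)-3-hydroxy-4,6-bis{[3,4,5-tris(benzyloxy)benzyl]oxy}-2-[3,4,5-tris(benzyloxy)phenyl]-2,3-dihydro-1-benzofuran-3-yl]methyl 4-methylbenzenesulfonate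
Conditions: TsCl, pyridine, CH2Cl2, 0 °C
Reagents that add atoms: 4-methylbenzenesulfonyl chloride, Cc1ccc(cc1)S(=O)(=O)Cl
Why: Selective sulfonylation of the primary hydroxyl next to the hindered tertiary one gives the semipinacol substrate, which is used at once without heating.

Step 8
Reactants: 12 [(2R,3R)-3-hydroxy-4,6-bis{[3,4,5-tris(benzyloxy)benzyl]oxy}-2-[3,4,5-tris(benzyloxy)phenyl]-2,3-dihydro-1-benzofuran-3-yl]methyl 4-methylbenzenesulfonate
Product: 14 (2R,3R)-5,7-bis{[3,4,5-tris(benzyloxy)benzyl]oxy}-2-[3,4,5-tris(benzyloxy)phenyl]chroman-3-ol, via flavan-3-one 13 (not isolated)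
Conditions: LiClO4, CaCO3, THF, 50 °C; then LiBH(s-Bu)3, THF, −78 °C
Reagents that add atoms: none
Why: LiClO4 assists ionization of the primary tosylate while the ring A carbon C3a (ortho to O1 and to the 4-ether oxygen, para to the 6-ether oxygen) bridges C3 and the exocyclic carbon and then shifts fully to it as a lone pair of the C3 hydroxyl closes to the carbonyl, so the furan ring O1–C2–C3–C3a–C7a takes up the exocyclic carbon and becomes the pyran ring O1–C2–C3(=O)–C4–C4a–C8a of ketone 13. The closest known reaction type is the semipinacol (Tiffeneau–Demjanov-type) ring expansion of 1-(sulfonyloxymethyl)cycloalkan-1-ols under LiClO4/CaCO3, followed by the known cis-selective LiBH(s-Bu)3 reduction of benzyl-protected flavan-3-ones. The six-membered ring is made by ring enlargement through the 1,2-shift and not by an end-to-end cyclization, so no exo or endo closure mode is involved. C2 (set in step 4) is not touched by the shift, and the new C3 stereocenter is set by substrate control in the second stage: the bulky hydride should attack the carbonyl along the equatorial direction and give the axial 3-OH cis to the equatorial C2 aryl group, that is (2R,3R). The step needs migration of C3a and not of C2, no epoxide closure and no enolization at C2: the trioxygenated aryl is by far the better migrating group, CaCO3 only scavenges TsOH and leaves the alcohol un-ionized, and the ketone is reduced cold in the same flask without isolation.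

Step 9
Reactants: 15 (−)-epigallocatechin
Product: 16 (2R,3R)-5,7-bis(benzyloxy)-2-[3,4,5-tris(benzyloxy)phenyl]chroman-3-ol
Conditions: BnBr, K2CO3, DMF, rt
Reagents that add atoms: benzyl bromide, BrCc1ccccc1
Why: Williamson etherification of the five phenolic OH groups; the secondary 3-OH is not deprotonated by K2CO3 and stays free, and C2 and C3 are untouched.

Step 10
Reactants: 16 (2R,3R)-5,7-bis(benzyloxy)-2-[3,4,5-tris(benzyloxy)phenyl]chroman-3-ol
Product: 17 (2R,3R,4S)-5,7-bis(benzyloxy)-4-(2-ethoxyethoxy)-2-[3,4,5-tris(benzyloxy)phenyl]chroman-3-ol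
Conditions: DDQ, 2-ethoxyethanol, CH2Cl2, rt
Reagents that add atoms: 2-ethoxyethanol, CCOCCO
Why: DDQ abstracts hydride from the doubly activated benzylic C4 and the resulting quinone methide-type cation is trapped by the alcohol anti to the axial 3-OH, giving the 4β ether (3,4-trans), a known oxidation of benzylated flavan-3-ols.

Step 11
Reactants: 17 (2R,3R,4S)-5,7-bis(benzyloxy)-4-(2-ethoxyethoxy)-2-[3,4,5-tris(benzyloxy)phenyl]chroman-3-ol; 18 3,4,5-tris(benzyloxy)benzoic acid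
Product: 19 (2R,3R,4S)-5,7-bis(benzyloxy)-4-(2-ethoxyethoxy)-2-[3,4,5-tris(benzyloxy)phenyl]chroman-3-yl 3,4,5-tris(benzyloxy)benzoate
Conditions: DCC, DMAP, CH2Cl2, rt
Reagents that add atoms: none
Why: Steglich esterification of the axial 3-OH installs the protected gallate without touching a stereocenter.

Step 12
Reactants: 19 (2R,3R,4S)-5,7-bis(benzyloxy)-4-(2-ethoxyethoxy)-2-[3,4,5-tris(benzyloxy)phenyl]chroman-3-yl 3,4,5-tris(benzyloxy)benzoate; 14 (2R,3R)-5,7-bis{[3,4,5-tris(benzyloxy)benzyl]oxy}-2-[3,4,5-tris(benzyloxy)phenyl]chroman-3-ol (3 equiv; the excess is recovered)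
Product: 20 protected dimer in which C4 of the galloylated unit is bound 4β to C8 of unit 14
Conditions: Me3SiOTf (cat.), CH2Cl2, −78 °C; Et3N
Reagents that add atoms: none
Why: Lewis-acid ionization of the C4 ether gives the flavan-4-yl cation, which C8 of 14 should attack (Friedel–Crafts alkylation) anti to the axial 3-acyloxy group to set C4 as 4β (3,4-trans); C8 is preferred over C6, which lies between two bulky benzyl-type ethers, and excess nucleophile suppresses chain growth.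

Step 13
Reactants: 20 protected dimer (2.5 equiv; the excess is recovered); 17 (2R,3R,4S)-5,7-bis(benzyloxy)-4-(2-ethoxyethoxy)-2-[3,4,5-tris(benzyloxy)phenyl]chroman-3-ol
Product: 21 protected trimer in which C4 of unit 17 is bound 4β to C8 of the galloylated unit of 20
Conditions: Me3SiOTf (cat.), CH2Cl2, −78 to −40 °C; Et3N
Reagents that add atoms: none
Why: The same flavan-4-yl cation coupling; the cation from 17 should be attacked by the only unsubstituted C8 of 20 (on the galloylated unit, the C6 positions each lying between two ethers), again anti to the axial C3 oxygen to give the 4β bond.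

Step 14
Reactants: 21 protected trimer
Product: 22 epigallocatechin-(4β→8)-epigallocatechin 3-O-gallate-(4β→8)-epigallocatechin
Conditions: H2 (1 atm), Pd(OH)2/C, THF/MeOH/H2O, rt
Reagents that add atoms: none
Why: Hydrogenolysis should cleave all twenty-four benzylic C–O bonds (the two large benzyl-type ethers at the aryl-O–CH2 bond, then their own benzyl groups), while the gallate ester, the interflavan bonds and all stereocenters are inert to these conditions.

**Compound list**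

1 | phloroglucinol (benzene-1,3,5-triol) | Oc1cc(O)cc(O)c1 | starting material

2 | [3,4,5-tris(benzyloxy)phenyl]methanol | OCc1cc(OCc2ccccc2)c(OCc2ccccc2)c(OCc2ccccc2)c1 | starting material

3 | 1,3,5-tris{[3,4,5-tris(benzyloxy)benzyl]oxy}benzene | c1(OCc7cc(OCc8ccccc8)c(OCc8ccccc8)c(OCc8ccccc8)c7)cc(OCc7cc(OCc8ccccc8)c(OCc8ccccc8)c(OCc8ccccc8)c7)cc(OCc7cc(OCc8ccccc8)c(OCc8ccccc8)c(OCc8ccccc8)c7)c1 | intermediate

4 | 2-oxo-2-(2,4,6-tris{[3,4,5-tris(benzyloxy)benzyl]oxy}phenyl)acetyl chloride | ClC(=O)C(=O)c1c(OCc7cc(OCc8ccccc8)c(OCc8ccccc8)c(OCc8ccccc8)c7)cc(OCc7cc(OCc8ccccc8)c(OCc8ccccc8)c(OCc8ccccc8)c7)cc1OCc7cc(OCc8ccccc8)c(OCc8ccccc8)c(OCc8ccccc8)c7 | intermediate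

5 | methyl 2-oxo-2-(2,4,6-tris{[3,4,5-tris(benzyloxy)benzyl]oxy}phenyl)acetate | COC(=O)C(=O)c1c(OCc7cc(OCc8ccccc8)c(OCc8ccccc8)c(OCc8ccccc8)c7)cc(OCc7cc(OCc8ccccc8)c(OCc8ccccc8)c(OCc8ccccc8)c7)cc1OCc7cc(OCc8ccccc8)c(OCc8ccccc8)c(OCc8ccccc8)c7 | intermediate

6 | tosylhydrazone of 5 (C=N geometry not defined) | COC(=O)C(=NNS(=O)(=O)c2ccc(C)cc2)c1c(OCc7cc(OCc8ccccc8)c(OCc8ccccc8)c(OCc8ccccc8)c7)cc(OCc7cc(OCc8ccccc8)c(OCc8ccccc8)c(OCc8ccccc8)c7)cc1OCc7cc(OCc8ccccc8)c(OCc8ccccc8)c(OCc8ccccc8)c7 | intermediate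

7 | methyl 2-diazo-2-(2,4,6-tris{[3,4,5-tris(benzyloxy)benzyl]oxy}phenyl)acetate | COC(=O)C(=[N+]=[N-])c1c(OCc7cc(OCc8ccccc8)c(OCc8ccccc8)c(OCc8ccccc8)c7)cc(OCc7cc(OCc8ccccc8)c(OCc8ccccc8)c(OCc8ccccc8)c7)cc1OCc7cc(OCc8ccccc8)c(OCc8ccccc8)c(OCc8ccccc8)c7 | intermediate

8 | methyl (2S,3R)-4,6-bis{[3,4,5-tris(benzyloxy)benzyl]oxy}-2-[3,4,5-tris(benzyloxy)phenyl]-2,3-dihydro-1-benzofuran-3-carboxylate (aryl and ester cis) | COC(=O)[C@H]1[C@@H](c5cc(OCc9ccccc9)c(OCc9ccccc9)c(OCc9ccccc9)c5)Oc2cc(OCc7cc(OCc8ccccc8)c(OCc8ccccc8)c(OCc8ccccc8)c7)cc(OCc7cc(OCc8ccccc8)c(OCc8ccccc8)c(OCc8ccccc8)c7)c12 | intermediate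

9 | potassium ester enolate of 8 (C3 planar, C2 unchanged) | [K+].[O-]C(OC)=C1[C@@H](c5cc(OCc9ccccc9)c(OCc9ccccc9)c(OCc9ccccc9)c5)Oc2cc(OCc7cc(OCc8ccccc8)c(OCc8ccccc8)c(OCc8ccccc8)c7)cc(OCc7cc(OCc8ccccc8)c(OCc8ccccc8)c(OCc8ccccc8)c7)c12 | intermediate

10 | methyl (2R,3S)-3-hydroxy-4,6-bis{[3,4,5-tris(benzyloxy)benzyl]oxy}-2-[3,4,5-tris(benzyloxy)phenyl]-2,3-dihydro-1-benzofuran-3-carboxylate (3-OH trans to the 2-aryl group) | COC(=O)[C@@]1(O)[C@@H](c5cc(OCc9ccccc9)c(OCc9ccccc9)c(OCc9ccccc9)c5)Oc2cc(OCc7cc(OCc8ccccc8)c(OCc8ccccc8)c(OCc8ccccc8)c7)cc(OCc7cc(OCc8ccccc8)c(OCc8ccccc8)c(OCc8ccccc8)c7)c12 | intermediate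

11 | (2R,3R)-3-(hydroxymethyl)-4,6-bis{[3,4,5-tris(benzyloxy)benzyl]oxy}-2-[3,4,5-tris(benzyloxy)phenyl]-2,3-dihydro-1-benzofuran-3-ol | OC[C@@]1(O)[C@@H](c5cc(OCc9ccccc9)c(OCc9ccccc9)c(OCc9ccccc9)c5)Oc2cc(OCc7cc(OCc8ccccc8)c(OCc8ccccc8)c(OCc8ccccc8)c7)cc(OCc7cc(OCc8ccccc8)c(OCc8ccccc8)c(OCc8ccccc8)c7)c12 | intermediate

12 | [(2R,3R)-3-hydroxy-4,6-bis{[3,4,5-tris(benzyloxy)benzyl]oxy}-2-[3,4,5-tris(benzyloxy)phenyl]-2,3-dihydro-1-benzofuran-3-yl]methyl 4-methylbenzenesulfonate | Cc1ccc(cc1)S(=O)(=O)OC[C@@]1(O)[C@@H](c5cc(OCc9ccccc9)c(OCc9ccccc9)c(OCc9ccccc9)c5)Oc2cc(OCc7cc(OCc8ccccc8)c(OCc8ccccc8)c(OCc8ccccc8)c7)cc(OCc7cc(OCc8ccccc8)c(OCc8ccccc8)c(OCc8ccccc8)c7)c12 | intermediate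

13 | (2R)-5,7-bis{[3,4,5-tris(benzyloxy)benzyl]oxy}-2-[3,4,5-tris(benzyloxy)phenyl]chroman-3-one | c1(OCc7cc(OCc8ccccc8)c(OCc8ccccc8)c(OCc8ccccc8)c7)cc(OCc7cc(OCc8ccccc8)c(OCc8ccccc8)c(OCc8ccccc8)c7)c2c(c1)O[C@H](c5cc(OCc9ccccc9)c(OCc9ccccc9)c(OCc9ccccc9)c5)C(=O)C2 | intermediate

14 | (2R,3R)-5,7-bis{[3,4,5-tris(benzyloxy)benzyl]oxy}-2-[3,4,5-tris(benzyloxy)phenyl]chroman-3-ol (protected epigallocatechin, 2,3-cis) | c1(OCc7cc(OCc8ccccc8)c(OCc8ccccc8)c(OCc8ccccc8)c7)cc(OCc7cc(OCc8ccccc8)c(OCc8ccccc8)c(OCc8ccccc8)c7)c2c(c1)O[C@H](c5cc(OCc9ccccc9)c(OCc9ccccc9)c(OCc9ccccc9)c5)[C@H](O)C2 | intermediate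

15 | (−)-epigallocatechin, (2R,3R)-2-(3,4,5-trihydroxyphenyl)chroman-3,5,7-triol | Oc1cc(O)c2c(c1)O[C@H](c1cc(O)c(O)c(O)c1)[C@H](O)C2 | starting material

16 | (2R,3R)-5,7-bis(benzyloxy)-2-[3,4,5-tris(benzyloxy)phenyl]chroman-3-ol | c1(OCc9ccccc9)cc(OCc9ccccc9)c2c(c1)O[C@H](c5cc(OCc9ccccc9)c(OCc9ccccc9)c(OCc9ccccc9)c5)[C@H](O)C2 | intermediate

17 | (2R,3R,4S)-5,7-bis(benzyloxy)-4-(2-ethoxyethoxy)-2-[3,4,5-tris(benzyloxy)phenyl]chroman-3-ol (4β ether, trans to 3-OH) | CCOCCO[C@H]1c2c(OCc9ccccc9)cc(OCc9ccccc9)cc2O[C@H](c5cc(OCc9ccccc9)c(OCc9ccccc9)c(OCc9ccccc9)c5)[C@@H]1O | intermediate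

18 | 3,4,5-tris(benzyloxy)benzoic acid | OC(=O)c1cc(OCc2ccccc2)c(OCc2ccccc2)c(OCc2ccccc2)c1 | starting material

19 | (2R,3R,4S)-5,7-bis(benzyloxy)-4-(2-ethoxyethoxy)-2-[3,4,5-tris(benzyloxy)phenyl]chroman-3-yl 3,4,5-tris(benzyloxy)benzoate | CCOCCO[C@H]1c2c(OCc9ccccc9)cc(OCc9ccccc9)cc2O[C@H](c5cc(OCc9ccccc9)c(OCc9ccccc9)c(OCc9ccccc9)c5)[C@@H]1OC(=O)c6cc(OCc9ccccc9)c(OCc9ccccc9)c(OCc9ccccc9)c6 | intermediate

20 | protected dimer: penta-O-benzyl-3-O-[3,4,5-tris(benzyloxy)benzoyl]epigallocatechin (2R,3R,4R) bound 4β→8 to unit 14 (2R,3R) | O=C(O[C@@H]1[C@@H](c2c(OCc7cc(OCc8ccccc8)c(OCc8ccccc8)c(OCc8ccccc8)c7)cc(OCc7cc(OCc8ccccc8)c(OCc8ccccc8)c(OCc8ccccc8)c7)c3c2O[C@H](c5cc(OCc9ccccc9)c(OCc9ccccc9)c(OCc9ccccc9)c5)[C@H](O)C3)c2c(OCc9ccccc9)cc(OCc9ccccc9)cc2O[C@@H]1c5cc(OCc9ccccc9)c(OCc9ccccc9)c(OCc9ccccc9)c5)c6cc(OCc9ccccc9)c(OCc9ccccc9)c(OCc9ccccc9)c6 | intermediate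

21 | protected trimer: penta-O-benzylepigallocatechin (2R,3R,4R) bound 4β→8 to the galloylated unit (2R,3R,4S) of 20, which is bound 4β→8 to unit 14 (2R,3R) | O=C(O[C@@H]1[C@@H](c2c(OCc7cc(OCc8ccccc8)c(OCc8ccccc8)c(OCc8ccccc8)c7)cc(OCc7cc(OCc8ccccc8)c(OCc8ccccc8)c(OCc8ccccc8)c7)c3c2O[C@H](c5cc(OCc9ccccc9)c(OCc9ccccc9)c(OCc9ccccc9)c5)[C@H](O)C3)c2c(OCc9ccccc9)cc(OCc9ccccc9)c([C@H]3c4c(OCc9ccccc9)cc(OCc9ccccc9)cc4O[C@H](c5cc(OCc9ccccc9)c(OCc9ccccc9)c(OCc9ccccc9)c5)[C@@H]3O)c2O[C@@H]1c5cc(OCc9ccccc9)c(OCc9ccccc9)c(OCc9ccccc9)c5)c6cc(OCc9ccccc9)c(OCc9ccccc9)c(OCc9ccccc9)c6 | intermediate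

22 | epigallocatechin-(4β→8)-epigallocatechin 3-O-gallate-(4β→8)-epigallocatechin (CNP0278699.1) | O=C(O[C@@H]1[C@@H](c2c(O)cc(O)c3c2O[C@H](c2cc(O)c(O)c(O)c2)[C@H](O)C3)c2c(O)cc(O)c([C@H]3c4c(O)cc(O)cc4O[C@H](c4cc(O)c(O)c(O)c4)[C@@H]3O)c2O[C@@H]1c1cc(O)c(O)c(O)c1)c1cc(O)c(O)c(O)c1 | target

**Step count and risks**

Total step count: 14. Longest linear sequence: 11 steps (steps 1 to 8, then 12, 13 and 14).

Step 8. The risk is competition of the C3 oxygen with the aryl group for the CH2OTs carbon (closure to a spiro-epoxide), loss of water from the tertiary benzylic carbinol with aromatization of the furan ring, and loss of the C2 configuration by enolization of ketone 13 before it is reduced. The fallback is a Tiffeneau–Demjanov ring expansion that sets out from hydroxy ester 10 and comes back to the route at 14. Ammonolysis of 10 (NH3, MeOH) gives the primary carboxamide F1, LiAlH4 in THF reduces it to the amino alcohol F2, and diazotization (NaNO2, aqueous AcOH, 0 °C) gives ketone 13 by the same aryl shift with loss of N2 under conditions in which no alkoxide exists. Ketone 13 is then reduced directly with LiBH(s-Bu)3 at −78 °C to 14.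

Step 13. The risk is self-condensation of electrophile 17 through its own free C8 (chain growth to oligomers) and attack on 20 at a C6 position (poor regioselectivity). The fallback is capping of C8 in the electrophile; it sets out from 16 and comes back to the route at 22. Bromination of 16 (NBS, CH2Cl2, −40 °C) gives the 8-bromo ether F3, and DDQ with 2-ethoxyethanol gives the C8-blocked electrophile F4. F4 can be used in excess with 20 under Me3SiOTf to give the bromo trimer F5. Hydrogenolysis of F5 with H2, Pd(OH)2/C and Et3N removes the bromine together with the benzyl groups and gives 22.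

Step 12. The risk is acid-induced loss of the electron-rich 3,4,5-tris(benzyloxy)benzyl ethers of 14, with benzyl transfer to the arene, under the silyl triflate. The fallback is thiophilic activation under non-acidic conditions; it sets out from 19 and comes back to the route at 20. Exchange of the C4 ether of 19 for a 2-benzothiazolylthio group (2-mercaptobenzothiazole, AlMe3, CH2Cl2) gives the thioether F6, and AgBF4 in THF at 0 °C ionizes it in the presence of 14 to give 20.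

**Further compounds**

F1 | step 8 | (2R,3S)-3-hydroxy-4,6-bis{[3,4,5-tris(benzyloxy)benzyl]oxy}-2-[3,4,5-tris(benzyloxy)phenyl]-2,3-dihydro-1-benzofuran-3-carboxamide | NC(=O)[C@@]1(O)[C@@H](c5cc(OCc9ccccc9)c(OCc9ccccc9)c(OCc9ccccc9)c5)Oc2cc(OCc7cc(OCc8ccccc8)c(OCc8ccccc8)c(OCc8ccccc8)c7)cc(OCc7cc(OCc8ccccc8)c(OCc8ccccc8)c(OCc8ccccc8)c7)c12

F2 | step 8 | (2R,3R)-3-(aminomethyl)-4,6-bis{[3,4,5-tris(benzyloxy)benzyl]oxy}-2-[3,4,5-tris(benzyloxy)phenyl]-2,3-dihydro-1-benzofuran-3-ol | NC[C@@]1(O)[C@@H](c5cc(OCc9ccccc9)c(OCc9ccccc9)c(OCc9ccccc9)c5)Oc2cc(OCc7cc(OCc8ccccc8)c(OCc8ccccc8)c(OCc8ccccc8)c7)cc(OCc7cc(OCc8ccccc8)c(OCc8ccccc8)c(OCc8ccccc8)c7)c12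

F3 | step 13 | (2R,3R)-5,7-bis(benzyloxy)-8-bromo-2-[3,4,5-tris(benzyloxy)phenyl]chroman-3-ol | c1(OCc9ccccc9)cc(OCc9ccccc9)c2c(c1Br)O[C@H](c5cc(OCc9ccccc9)c(OCc9ccccc9)c(OCc9ccccc9)c5)[C@H](O)C2

F4 | step 13 | (2R,3R,4S)-5,7-bis(benzyloxy)-8-bromo-4-(2-ethoxyethoxy)-2-[3,4,5-tris(benzyloxy)phenyl]chroman-3-ol | CCOCCO[C@H]1c2c(OCc9ccccc9)cc(OCc9ccccc9)c(Br)c2O[C@H](c5cc(OCc9ccccc9)c(OCc9ccccc9)c(OCc9ccccc9)c5)[C@@H]1O

F5 | step 13 | 8-bromo derivative of trimer 21 (bromine at C8 of the upper unit) | O=C(O[C@@H]1[C@@H](c2c(OCc7cc(OCc8ccccc8)c(OCc8ccccc8)c(OCc8ccccc8)c7)cc(OCc7cc(OCc8ccccc8)c(OCc8ccccc8)c(OCc8ccccc8)c7)c3c2O[C@H](c5cc(OCc9ccccc9)c(OCc9ccccc9)c(OCc9ccccc9)c5)[C@H](O)C3)c2c(OCc9ccccc9)cc(OCc9ccccc9)c([C@H]3c4c(OCc9ccccc9)cc(OCc9ccccc9)c(Br)c4O[C@H](c5cc(OCc9ccccc9)c(OCc9ccccc9)c(OCc9ccccc9)c5)[C@@H]3O)c2O[C@@H]1c5cc(OCc9ccccc9)c(OCc9ccccc9)c(OCc9ccccc9)c5)c6cc(OCc9ccccc9)c(OCc9ccccc9)c(OCc9ccccc9)c6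

F6 | step 12 | (2R,3S,4S)-4-(1,3-benzothiazol-2-ylsulfanyl)-5,7-bis(benzyloxy)-2-[3,4,5-tris(benzyloxy)phenyl]chroman-3-yl 3,4,5-tris(benzyloxy)benzoate (4β thioether, same spatial arrangement as 19) | c1ccc2sc(nc2c1)S[C@H]1c2c(OCc9ccccc9)cc(OCc9ccccc9)cc2O[C@H](c5cc(OCc9ccccc9)c(OCc9ccccc9)c(OCc9ccccc9)c5)[C@@H]1OC(=O)c6cc(OCc9ccccc9)c(OCc9ccccc9)c(OCc9ccccc9)c6
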